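**Plan**

1. Numbering: ring C1 (C=O), C2=C3, C4 (CHOH), C5 (CHOH), C6 (quaternary carbinol); chain C1'–C17' with the Z-alkene at C8'=C9'.
2. Retrosynthetic cuts, in order: the acetonide and silyl ether; the C1 carbonyl back to a carbinol; C1–O and C4–O, both returned to one O2 molecule through the O–O bond of an endoperoxide; C2'–C3' (alkyl–alkyl coupling); C1'=C2' (methylenation); C5–O and C6–O (enzymatic dihydroxylation of benzoic acid, whose carboxyl carbon is C1').
3. Enabling feature: the oxygens on C1 and C4 sit 1,4 across the C2=C3 double bond of the six-membered ring, the imprint of a 2,3-dioxabicyclo[2.2.2]oct-5-ene. The cis-diol on C5/C6 with fully substituted C6 is the ipso,ortho-dihydrodiol of a benzoate.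
4. Forward: the carbocycle is the benzene ring of benzoic acid; a dioxolane is closed on the diol; the chain is joined by methylenation and B-alkyl Suzuki coupling; the peroxide ring closes in the key step and is opened by reduction; C4–OH is silylated, C1–OH oxidised, and acid frees the triol.
5. Stereochemistry: C5 and C6 come from the dioxygenase; C1 and C4 from addition of singlet oxygen anti to the dioxolane (C1 is later oxidised, C4 stays); the Z-alkene from Lindlar semihydrogenation.

Key step: step 9

Assumption: the blocked mutant Ralstonia eutropha B9 (no cis-diol dehydrogenase) is on hand as a whole-cell catalyst, so the route starts from benzoic acid itself.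
Remark: the peroxide is opened by reduction and the two allylic hydroxyls are told apart by size, because a base-induced Kornblum–DeLaMare opening would have to remove the more hindered bridgehead hydrogen at C1.

**Route**

Step 1
Reactants: 1 benzoic acid
Product: 2 (1S,2R)-1,2-dihydroxycyclohexa-3,5-diene-1-carboxylic acid
Conditions: Ralstonia eutropha B9 whole cells, sodium benzoate feed, fructose, mineral salts medium, air, 30 °C, pH 7; acidify to pH 3, EtOAc extraction
Reagents that add atoms: dioxygen, O=O
Why: Enzymatic arene cis-dihydroxylation by benzoate 1,2-dioxygenase adds dioxygen across the ipso and ortho carbons from one face, and because the mutant cannot dehydrogenate the diol it accumulates with both stereocentres (the later C6 and C5) set by the enzyme.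

Step 2
Reactants: 2 (1S,2R)-1,2-dihydroxycyclohexa-3,5-diene-1-carboxylic acid
Product: 3 (3aS,7aR)-2,2-dimethyl-3a,7a-dihydro-1,3-benzodioxole-3a-carboxylic acid
Conditions: 2,2-dimethoxypropane, TsOH·H2O (cat.), acetone, 0 °C → rt
Reagents that add atoms: 2,2-dimethoxypropane, COC(C)(C)OC
Why: Acid-catalysed transketalisation closes the five-membered dioxolane on the cis-diol quickly enough at room temperature to outrun dehydrative aromatisation of the dienediol.

Step 3
Reactants: 3 (3aS,7aR)-2,2-dimethyl-3a,7a-dihydro-1,3-benzodioxole-3a-carboxylic acid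
Product: 4 methyl (3aS,7aR)-2,2-dimethyl-3a,7a-dihydro-1,3-benzodioxole-3a-carboxylate
Conditions: MeI, K2CO3, DMF, rt
Reagents that add atoms: iodomethane, CI
Why: O-alkylation of the carboxylate (SN2 on iodomethane) under mildly basic conditions leaves the acid-sensitive diene acetonide untouched.

Step 4
Reactants: 4 methyl (3aS,7aR)-2,2-dimethyl-3a,7a-dihydro-1,3-benzodioxole-3a-carboxylate
Product: 5 (3aS,7aR)-2,2-dimethyl-3a,7a-dihydro-1,3-benzodioxole-3a-carbaldehyde
Conditions: i-Bu2AlH (DIBAL-H, 1.1 equiv), CH2Cl2, −78 °C; MeOH quench, aqueous potassium sodium tartrate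
Reagents that add atoms: none
Why: Partial ester reduction with DIBAL-H works because at −78 °C the aluminium hemiacetal, held by chelation to the neighbouring dioxolane oxygen, does not collapse until work-up, so the aldehyde is released only after the hydride has been quenched.

Step 5
Reactants: 5 (3aS,7aR)-2,2-dimethyl-3a,7a-dihydro-1,3-benzodioxole-3a-carbaldehyde
Product: 6 (3aS,7aR)-3a-ethenyl-2,2-dimethyl-3a,7a-dihydro-1,3-benzodioxole
Conditions: Ph3PCH3Br, KOtBu, THF, 0 °C → rt
Reagents that add atoms: methyltriphenylphosphonium bromide, C[P+](c1ccccc1)(c1ccccc1)c1ccccc1.[Br-]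
Why: Wittig methylenation of a non-enolisable aldehyde with the unstabilised ylide is reliable and turns the former carboxyl carbon into C1' of a vinyl group without touching the quaternary centre.

Step 6
Reactants: 7 1-decyne; 8 1,5-dibromopentane
Product: 10 1-bromopentadec-6-yne, via lithium dec-1-ynide 9 (not isolated)
Conditions: n-BuLi, THF, −78 → 0 °C; then 8 (3 equiv), DMPU, −78 °C → rt
Reagents that add atoms: none
Why: Alkylation of a lithium acetylide (SN2) with an excess of the α,ω-dibromide in the presence of DMPU gives the mono-substitution product, the excess suppressing reaction at both ends.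

Step 7
Reactants: 10 1-bromopentadec-6-yne
Product: 11 (Z)-1-bromopentadec-6-ene
Conditions: H2 (1 atm), Pd/CaCO3 poisoned with Pb(OAc)2 (Lindlar catalyst), quinoline, hexane, rt
Reagents that add atoms: none
Why: Lindlar semihydrogenation delivers both hydrogens to one face of the alkyne on the catalyst surface, which fixes the Z geometry, and a primary alkyl bromide is inert to the poisoned catalyst.

Step 8
Reactants: 6 (3aS,7aR)-3a-ethenyl-2,2-dimethyl-3a,7a-dihydro-1,3-benzodioxole; 11 (Z)-1-bromopentadec-6-ene
Product: 13 (3aS,7aR)-3a-[(Z)-heptadec-8-en-1-yl]-2,2-dimethyl-3a,7a-dihydro-1,3-benzodioxole, via B-alkyl-9-borabicyclononane 12 (not isolated)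
Conditions: 9-BBN (9-borabicyclo[3.3.1]nonane, 0.5 M in THF, 1.05 equiv), THF, 0 °C → rt; then 11, Pd(OAc)2 (cat.), PCy3 (cat.), K3PO4·H2O, THF, rt
Reagents that add atoms: none
Why: 9-BBN hydroborates the monosubstituted vinyl group anti-Markovnikov much faster than the cis-disubstituted ring alkenes, and the primary alkylborane then undergoes B-alkyl Suzuki–Miyaura alkyl–alkyl coupling, in which the bulky electron-rich PCy3 lets zerovalent palladium insert into the primary C–Br bond and lets transmetalation outpace β-hydride elimination.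

Step 9
Reactants: 13 (3aS,7aR)-3a-[(Z)-heptadec-8-en-1-yl]-2,2-dimethyl-3a,7a-dihydro-1,3-benzodioxole
Product: 14 (3aR,4R,7S,7aR)-3a-[(Z)-heptadec-8-en-1-yl]-2,2-dimethyl-3a,4,7,7a-tetrahydro-4,7-epidioxy-1,3-benzodioxole (peroxide bridge anti to the dioxolane)
Conditions: O2 (bubbled), tetraphenylporphyrin (1 mol%), CH2Cl2, −78 °C, visible light, stopped when 13 is consumed
Reagents that add atoms: dioxygen, O=O
Why: Energy transfer from photoexcited tetraphenylporphyrin converts ground-state dioxygen into singlet oxygen, which adds as a 2π partner across C1 and C4 of the ring-locked s-cis diene in a concerted, suprafacial hetero-[4+2] cycloaddition that forms both C–O bonds at once. The closest known reaction type is the sensitised photooxygenation of cyclohexa-1,3-dienes, arene cis-dihydrodiol acetonides included, to 2,3-dioxabicyclo[2.2.2]oct-5-enes. The one new ring, the six-membered 1,2-dioxane made of C1, O, O, C4, C3 and C2, closes by cycloaddition and not by stepwise cyclisation, turning the carbocycle into a bicyclo[2.2.2] cage. The two new stereocentres C1 and C4 are set together by the face of approach, which is dictated by the cis-fused dioxolane: its oxygens and gem-dimethyl carbon cover one face sterically and repel the incoming oxygen electrostatically, so the peroxide bridge forms anti to it and C4–O ends up trans to C5–O. The flexible C1' methylene on the open face is the only obstacle there and is expected to be a minor one. The step also needs chemoselectivity for the diene over the isolated Z-alkene of the chain (Schenck ene reaction), secured by the much higher reactivity of a cyclic 1,3-diene towards singlet oxygen, by the low temperature and by ending the irradiation as soon as 13 is gone.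

Step 10
Reactants: 14 (3aR,4R,7S,7aR)-3a-[(Z)-heptadec-8-en-1-yl]-2,2-dimethyl-3a,4,7,7a-tetrahydro-4,7-epidioxy-1,3-benzodioxole
Product: 15 (3aS,4R,7S,7aR)-3a-[(Z)-heptadec-8-en-1-yl]-2,2-dimethyl-3a,4,7,7a-tetrahydro-1,3-benzodioxole-4,7-diol
Conditions: thiourea (1.5 equiv), MeOH/CH2Cl2, 0 °C → rt
Reagents that add atoms: none
Why: Thiourea reduction of a bicyclic endoperoxide cleaves only the O–O bond, so both C–O bonds persist and the cis-1,4-diol inherits the configuration of C1 and C4 unchanged.

Step 11
Reactants: 15 (3aS,4R,7S,7aR)-3a-[(Z)-heptadec-8-en-1-yl]-2,2-dimethyl-3a,4,7,7a-tetrahydro-1,3-benzodioxole-4,7-diol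
Product: 16 (3aS,4R,7S,7aR)-7-[(tert-butyldimethylsilyl)oxy]-3a-[(Z)-heptadec-8-en-1-yl]-2,2-dimethyl-3a,4,7,7a-tetrahydro-1,3-benzodioxol-4-ol (silyl ether on the ring C4 oxygen, free hydroxyl on ring C1)
Conditions: TBSCl (1.1 equiv), imidazole, DMAP (cat.), CH2Cl2, 0 °C
Reagents that add atoms: tert-butyldimethylsilyl chloride, CC(C)(C)[Si](C)(C)Cl
Why: Regioselective silylation by steric differentiation should take the C4 hydroxyl, which has only the C5 hydrogen beside it on its face, in preference to the neopentylic C1 hydroxyl, which is flanked by the quaternary C6 whose chain is cis to it.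

Step 12
Reactants: 16 (3aS,4R,7S,7aR)-7-[(tert-butyldimethylsilyl)oxy]-3a-[(Z)-heptadec-8-en-1-yl]-2,2-dimethyl-3a,4,7,7a-tetrahydro-1,3-benzodioxol-4-ol
Product: 17 (3aR,7S,7aR)-7-[(tert-butyldimethylsilyl)oxy]-3a-[(Z)-heptadec-8-en-1-yl]-2,2-dimethyl-7,7a-dihydro-1,3-benzodioxol-4(3aH)-one
Conditions: Dess–Martin periodinane, CH2Cl2, 0 °C → rt; aqueous Na2S2O3/NaHCO3 work-up
Reagents that add atoms: none
Why: Dess–Martin oxidation converts the hindered allylic C1 alcohol into the enone under non-basic conditions that spare the γ-silyloxy group, the acetonide and the Z-alkene, and the neighbouring C6 cannot epimerise because it is quaternary.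

Step 13
Reactants: 17 (3aR,7S,7aR)-7-[(tert-butyldimethylsilyl)oxy]-3a-[(Z)-heptadec-8-en-1-yl]-2,2-dimethyl-7,7a-dihydro-1,3-benzodioxol-4(3aH)-one
Product: 18 pleiogenone A, (4S,5R,6R)-6-[(Z)-heptadec-8-en-1-yl]-4,5,6-trihydroxycyclohex-2-en-1-one
Conditions: TFA/H2O/THF (3:1:1), 0 °C → rt
Reagents that add atoms: none
Why: Aqueous-acid hydrolysis cleaves the dioxolane at its ketal carbon and the silyl ether at silicon in one operation, so no ring C–O bond is broken, C4, C5 and C6 keep their configuration, and the isolated Z-alkene is not isomerised.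

**Compound list**

1 | benzoic acid | O=C(O)c1ccccc1 | starting material
2 | (1S,2R)-1,2-dihydroxycyclohexa-3,5-diene-1-carboxylic acid | OC(=O)[C@]1(O)C=CC=C[C@H]1O | intermediate
3 | (3aS,7aR)-2,2-dimethyl-3a,7a-dihydro-1,3-benzodioxole-3a-carboxylic acid | OC(=O)[C@]12C=CC=C[C@H]1OC(C)(C)O2 | intermediate
4 | methyl (3aS,7aR)-2,2-dimethyl-3a,7a-dihydro-1,3-benzodioxole-3a-carboxylate | COC(=O)[C@]12C=CC=C[C@H]1OC(C)(C)O2 | intermediate
5 | (3aS,7aR)-2,2-dimethyl-3a,7a-dihydro-1,3-benzodioxole-3a-carbaldehyde | O=C[C@]12C=CC=C[C@H]1OC(C)(C)O2 | intermediate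
6 | (3aS,7aR)-3a-ethenyl-2,2-dimethyl-3a,7a-dihydro-1,3-benzodioxole | C=C[C@]12C=CC=C[C@H]1OC(C)(C)O2 | intermediate
7 | 1-decyne | C#CCCCCCCCC | starting material
8 | 1,5-dibromopentane | BrCCCCCBr | starting material
9 | lithium dec-1-ynide | [Li]C#CCCCCCCCC | intermediate (not isolated)
10 | 1-bromopentadec-6-yne | BrCCCCCC#CCCCCCCCC | intermediate
11 | (Z)-1-bromopentadec-6-ene | BrCCCCC/C=C\CCCCCCCC | intermediate
12 | 9-{2-[(3aS,7aR)-2,2-dimethyl-3a,7a-dihydro-1,3-benzodioxol-3a-yl]ethyl}-9-borabicyclo[3.3.1]nonane | C1CC2CCCC(C1)B2CC[C@]12C=CC=C[C@H]1OC(C)(C)O2 | intermediate (not isolated)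
13 | (3aS,7aR)-3a-[(Z)-heptadec-8-en-1-yl]-2,2-dimethyl-3a,7a-dihydro-1,3-benzodioxole | CCCCCCCC/C=C\CCCCCCC[C@]1(OC(C)(C)O2)C=CC=C[C@H]12 | intermediate (key-step precursor)
14 | (3aR,4R,7S,7aR)-3a-[(Z)-heptadec-8-en-1-yl]-2,2-dimethyl-3a,4,7,7a-tetrahydro-4,7-epidioxy-1,3-benzodioxole | CCCCCCCC/C=C\CCCCCCC[C@]1(OC(C)(C)O2)[C@H]3C=C[C@H](OO3)[C@H]12 | intermediate (key-step product)
15 | (3aS,4R,7S,7aR)-3a-[(Z)-heptadec-8-en-1-yl]-2,2-dimethyl-3a,4,7,7a-tetrahydro-1,3-benzodioxole-4,7-diol | CCCCCCCC/C=C\CCCCCCC[C@]1(OC(C)(C)O2)[C@H](O)C=C[C@H](O)[C@H]12 | intermediate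
16 | (3aS,4R,7S,7aR)-7-[(tert-butyldimethylsilyl)oxy]-3a-[(Z)-heptadec-8-en-1-yl]-2,2-dimethyl-3a,4,7,7a-tetrahydro-1,3-benzodioxol-4-ol | CCCCCCCC/C=C\CCCCCCC[C@]1(OC(C)(C)O2)[C@H](O)C=C[C@H](O[Si](C)(C)C(C)(C)C)[C@H]12 | intermediate
17 | (3aR,7S,7aR)-7-[(tert-butyldimethylsilyl)oxy]-3a-[(Z)-heptadec-8-en-1-yl]-2,2-dimethyl-7,7a-dihydro-1,3-benzodioxol-4(3aH)-one | CCCCCCCC/C=C\CCCCCCC[C@]1(OC(C)(C)O2)C(=O)C=C[C@H](O[Si](C)(C)C(C)(C)C)[C@H]12 | intermediate
18 | pleiogenone A, (4S,5R,6R)-6-[(Z)-heptadec-8-en-1-yl]-4,5,6-trihydroxycyclohex-2-en-1-one | CCCCCCCC/C=C\CCCCCCC[C@]1(O)C(=O)C=C[C@H](O)[C@H]1O | target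

**Step count**

Total steps: 13. Longest linear sequence: 11 steps (steps 1–5 and 8–13, from benzoic acid); the bromide fragment takes steps 6–7.

**Steps most likely to fail, with fallbacks**

Step 8 (hydroboration and alkyl–alkyl coupling). What may go wrong is β-hydride elimination from the alkylpalladium intermediate, protodeboronation of the alkylborane, or competing hydroboration of the ring diene. The fallback joins the same C2'–C3' bond by a copper-catalysed Grignard–sulfonate coupling. It sets out from 6, which is hydroborated as before, and the borane 12 is oxidised (NaOH, H2O2, 0 °C) to 2-[(3aS,7aR)-2,2-dimethyl-3a,7a-dihydro-1,3-benzodioxol-3a-yl]ethanol F1. TsCl in pyridine gives 2-[(3aS,7aR)-2,2-dimethyl-3a,7a-dihydro-1,3-benzodioxol-3a-yl]ethyl 4-methylbenzenesulfonate F2. Bromide 11 and Mg turnings in THF give (Z)-pentadec-6-enylmagnesium bromide F3, which should displace the primary tosylate of F2 under Li2CuCl4 catalysis (THF, −20 → 0 °C). The fallback comes back to the route at 13.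

Step 9 (photooxygenation). What may go wrong is ene-type oxygenation of the chain alkene competing with the cycloaddition, so that allylic hydroperoxides build up before the diene is consumed. The fallback keeps the cycloaddition but carries the chain unsaturation through it as an alkyne, which singlet oxygen does not attack. It sets out from 6, which is hydroborated and coupled with bromoalkyne 10 under the conditions of step 8 to give (3aS,7aR)-3a-(heptadec-8-yn-1-yl)-2,2-dimethyl-3a,7a-dihydro-1,3-benzodioxole F4. Sensitised photooxygenation as in step 9 should give (3aR,4R,7S,7aR)-3a-(heptadec-8-yn-1-yl)-2,2-dimethyl-3a,4,7,7a-tetrahydro-4,7-epidioxy-1,3-benzodioxole F5. Thiourea then gives (3aS,4R,7S,7aR)-3a-(heptadec-8-yn-1-yl)-2,2-dimethyl-3a,4,7,7a-tetrahydro-1,3-benzodioxole-4,7-diol F6. Lindlar semihydrogenation (H2, Pd/CaCO3 poisoned with Pb(OAc)2, quinoline) sets the Z-alkene, and the fallback comes back to the route at 15.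

Step 4 (partial reduction). What may go wrong is over-reduction, because the aluminium hemiacetal may collapse before the quench and the freed aldehyde is reduced further. The fallback replaces the partial reduction by full reduction and re-oxidation. It sets out from 4, which LiAlH4 (THF, 0 °C) reduces to [(3aR,7aR)-2,2-dimethyl-3a,7a-dihydro-1,3-benzodioxol-3a-yl]methanol F7. Dess–Martin periodinane (CH2Cl2, 0 °C) oxidises this alcohol, and the fallback comes back to the route at 5.

**Further compounds**

F1 | step 8 | 2-[(3aS,7aR)-2,2-dimethyl-3a,7a-dihydro-1,3-benzodioxol-3a-yl]ethanol | OCC[C@]12C=CC=C[C@H]1OC(C)(C)O2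
F2 | step 8 | 2-[(3aS,7aR)-2,2-dimethyl-3a,7a-dihydro-1,3-benzodioxol-3a-yl]ethyl 4-methylbenzenesulfonate | Cc1ccc(cc1)S(=O)(=O)OCC[C@]12C=CC=C[C@H]1OC(C)(C)O2
F3 | step 8 | (Z)-pentadec-6-enylmagnesium bromide | Br[Mg]CCCCC/C=C\CCCCCCCC
F4 | step 9 | (3aS,7aR)-3a-(heptadec-8-yn-1-yl)-2,2-dimethyl-3a,7a-dihydro-1,3-benzodioxole | CCCCCCCCC#CCCCCCCC[C@]1(OC(C)(C)O2)C=CC=C[C@H]12
F5 | step 9 | (3aR,4R,7S,7aR)-3a-(heptadec-8-yn-1-yl)-2,2-dimethyl-3a,4,7,7a-tetrahydro-4,7-epidioxy-1,3-benzodioxole | CCCCCCCCC#CCCCCCCC[C@]1(OC(C)(C)O2)[C@H]3C=C[C@H](OO3)[C@H]12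
F6 | step 9 | (3aS,4R,7S,7aR)-3a-(heptadec-8-yn-1-yl)-2,2-dimethyl-3a,4,7,7a-tetrahydro-1,3-benzodioxole-4,7-diol | CCCCCCCCC#CCCCCCCC[C@]1(OC(C)(C)O2)[C@H](O)C=C[C@H](O)[C@H]12
F7 | step 4 | [(3aR,7aR)-2,2-dimethyl-3a,7a-dihydro-1,3-benzodioxol-3a-yl]methanol | OC[C@]12C=CC=C[C@H]1OC(C)(C)O2
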